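Count the incoming ligand in equivalents of starting complex, because the bench rule says one equivalent buys one exchange. Violet holds 1.00 equivalents, so the rule puts its whole charge at complex with one exchanged. The earlier runs refuse this: dawn, charged with 1.28 equivalents, reads at most 24 %, and spring and noon top out at 24 % and 24 %.

| setting | dawn | spring | noon | violet | amber | blue |
|---|---|---|---|---|---|---|
| starting complex | 0.050 M | 0.050 M | 0.050 M | 0.050 M | 0.050 M | 0.050 M |
| incoming ligand | 0.064 M | 0.083 M | 0.18 M | 0.0500 M | 0.100 M | 0.150 M |
| leaving ligand | 0.050 M | 0.050 M | 0.050 M | 0.0500 M | 0.0500 M | 0.0500 M |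
| remark | run made earlier | run made earlier | run made earlier |  |  |  |
| time |  |  |  | 40 h | 40 h | 40 h |

| run | time / h | complex with one exchanged / % | complex with two exchanged / % |
|---|---|---|---|
| dawn | 2.50 | 15 | 2 |
| dawn | 8.00 | 23 | 14 |
| dawn | 12.0 | 24 | 21 |
| dawn | 20.0 | 23 | 33 |
| dawn | 30.0 | 20 | 43 |
| spring | 2.50 | 13 | 7 |
| spring | 8.00 | 24 | 24 |
| spring | 12.0 | 22 | 33 |
| spring | 20.0 | 22 | 45 |
| spring | 30.0 | 14 | 57 |
| noon | 2.50 | 23 | 14 |
| noon | 4.00 | 24 | 27 |
| noon | 8.00 | 16 | 55 |
| noon | 15.0 | 8 | 83 |
| noon | 30.0 | 1 | 97 |

(each reading ± 2 percentage points)

- the earlier runs were read with a standard deviation of 2 percentage points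
- a reading or a percentage of leaving ligand counts all its forms, free or not

1. final complex with one exchanged, as a percentage of the starting complex charged, for each flask in turn (violet, amber, blue)

The rule's border is a ratio. Both exchanges draw on the same ligand at the same moment, so ligand and time cancel between them, and one number remains: r, the selectivity factor, the second exchange's rate constant over the first's. With a the fraction of starting complex left, and both exchanges taken as forward steps first order in incoming ligand, complex with one exchanged is a minus a to the power r, over r less one. In logarithms, when a falls one power of ten, a to the power r falls r powers, so in the tail the fraction is simply a over r less one. Noon at 15.0 h is such a tail: a reads 9.00 % against 8 % of complex with one exchanged, which gives the reading r = 2.12, rough at a scatter of 2 percentage points. The reading stands above one: complex with one exchanged reacts on as it forms, against the one-for-one rule. The law's peak is 24.1 %, the height dawn and spring read.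

That peak costs 0.736 equivalents of uptake. Violet's charge exceeds this, so my reckoning sets violet at 40 h slightly past the peak and a little under its height, with incoming ligand the limiting reagent of that flask. My reckoning sends amber and blue on into the tail.

The forecast gives 22 %, 11 % and 3 %, having found “little need for a reverse reaction”.

The flasks give 22.6 %, 10.5 % and 2.33 %, and the forecast stands.

    starting complex + incoming ligand → leaving ligand + complex with one exchanged (k = 3.24 × 10⁻⁴ M⁻¹ s⁻¹)
    complex with one exchanged + incoming ligand → leaving ligand + complex with two exchanged (k = 7.24 × 10⁻⁴ M⁻¹ s⁻¹)
    crystals ⇌ leaving ligand, rate k3*(cs3 - [leaving ligand]) while solid is left; crystals form when [leaving ligand] > cs3 (solubility = 39.0 mM, k = 0.00154 s⁻¹)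

In amber the second exchange alone, with incoming ligand as charged, has a half-life of 2.7 h, short against the 40 h of the run. Amber keeps 14 % of its starting complex at 40.0 h, and the law with r turns that into 11.1 % of complex with one exchanged. Blue keeps 2.9 % at 40.0 h, and the same law gives 2.54 % beside the 2.33 % found.

The numbers in the tables were computed with constants of no real substance, and the scatter is random.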